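**Plan**

- Retrosynthesis: the two O–benzyl bonds and the 7-O–methyl bond are cut first, then C5–C6 of ring A (Claisen closure of a chain ketone onto an ester, both carried by a 4-pyranone that is already ring C). Next come C7–C8 (acylation at the lateral carbon), then C4–C4a and O1–C2 of the pyranone, and finally the two C–C bonds of an arylpropiolic acid.
- Forward: ring B is bought as an aldehyde and extended to the arylpropiolic acid. Ring C is assembled from its chloride and methyl 4-methoxy-3-oxobutanoate, the C6–C7 unit is attached at C8, and ring A is closed last.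
- Enabling feature: in ring A the oxygens on C5, C7 and C8a sit on alternate carbons, as in a polyketide. C5 can therefore come from an ester on C4a and C7 from a chain ketone, the oxygens on C6 and C8 ride in as α-alkoxy groups of the chain, and O1 is already locked on C8a by ring C.
- Stereochemistry: the target has no stereocentre. The single centre met on the way (C8 of 11, racemic) becomes an sp2 ring carbon on aromatisation.

Key step: step 6

Remark: flavone numbering (O1, C2 to C8a, C1′ to C6′) is used for the atoms of all pyranone intermediates, and rotation about the C2–C1′ bond is taken as free, so no configuration has to be controlled.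

**Route**

Step 1
Reactants: 1 2-hydroxy-6-methoxybenzaldehyde
Product: 2 2-(benzyloxy)-6-methoxybenzaldehyde
Conditions: BnBr, K2CO3, DMF, 60 °C
Reagents that add atoms: benzyl bromide, BrCc1ccccc1
Why: Williamson ether synthesis at the only phenol; gentle heating overcomes its hydrogen bond to the aldehyde, which carbonate leaves untouched.

Step 2
Reactants: 2 2-(benzyloxy)-6-methoxybenzaldehyde
Product: 3 1-(benzyloxy)-2-(2,2-dibromoethenyl)-3-methoxybenzene
Conditions: CBr4, PPh3, CH2Cl2, 0 °C; hexane precipitation, filtration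
Reagents that add atoms: carbon tetrabromide, BrC(Br)(Br)Br
Why: Corey–Fuchs dibromo-olefination (Wittig-type reaction of the ylide Ph3P=CBr2), which tolerates aryl ethers and is routinely used on di-ortho-substituted benzaldehydes.

Step 3
Reactants: 3 1-(benzyloxy)-2-(2,2-dibromoethenyl)-3-methoxybenzene
Product: 5 3-[2-(benzyloxy)-6-methoxyphenyl]prop-2-ynoic acid, via lithium acetylide 4 (not isolated)
Conditions: n-BuLi (2.2 equiv), THF, −78 °C; CO2, −78 to 0 °C; aq. HCl
Reagents that add atoms: carbon dioxide, O=C=O
Why: second stage of the Corey–Fuchs sequence (bromine–lithium exchange and elimination to the lithium acetylide) followed by carboxylation of the acetylide; the aryl ethers should not be metalated at −78 °C.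

Step 4
Reactants: 5 3-[2-(benzyloxy)-6-methoxyphenyl]prop-2-ynoic acid, 6 methyl 4-methoxy-3-oxobutanoate
Product: 9 methyl 6-[2-(benzyloxy)-6-methoxyphenyl]-2-(methoxymethyl)-4-oxo-4H-pyran-3-carboxylate, via ynoyl chloride 7 (not isolated), via acyclic ynone 8 (not isolated)
Conditions: (COCl)2, cat. DMF, CH2Cl2, 0 °C to rt, evaporate; 6, MgCl2, Et3N, MeCN, 0 °C to rt; aq. HCl wash; cat. DBU, MeCN, rt
Reagents that add atoms: none
Why: Rathke-type magnesium-enolate C-acylation of the β-keto ester by the acid chloride, then base-catalysed 6-endo-dig oxa-Michael addition of the ketone enol oxygen to the ynone, the classical ynoyl chloride/β-keto ester route to 2,6-disubstituted 4-pyranone-3-carboxylates.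

Step 5
Reactants: 9 methyl 6-[2-(benzyloxy)-6-methoxyphenyl]-2-(methoxymethyl)-4-oxo-4H-pyran-3-carboxylate, 10 (benzyloxy)acetyl chloride
Product: 11 methyl 6-[2-(benzyloxy)-6-methoxyphenyl]-2-[3-(benzyloxy)-1-methoxy-2-oxopropyl]-4-oxo-4H-pyran-3-carboxylate (racemic at the side-chain methine)
Conditions: LiN(SiMe3)2 (2.2 equiv), THF, −78 °C; 10 (1.1 equiv), −78 °C; AcOH, −78 °C
Reagents that add atoms: none
Why: lateral (vinylogous) deprotonation of the 2-alkyl group of a 4-pyranone, made easier by the 3-ester, gives an extended enolate that undergoes Claisen-type C-acylation at its exocyclic carbon, the only site that restores the pyranone, while the second equivalent of base takes up the more acidic product so that proton transfer does not stall the reaction.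

Step 6
Reactants: 11 methyl 6-[2-(benzyloxy)-6-methoxyphenyl]-2-[3-(benzyloxy)-1-methoxy-2-oxopropyl]-4-oxo-4H-pyran-3-carboxylate
Product: 13 6-(benzyloxy)-2-[2-(benzyloxy)-6-methoxyphenyl]-5,7-dihydroxy-8-methoxy-4H-chromen-4-one, via keto tautomer 12 (not isolated)
Conditions: LiN(iPr)2 (3.2 equiv), THF, −78 to 0 °C; aq. HCl
Reagents that add atoms: none
Why: Proposed new method: the first equivalent of LiN(iPr)2 should remove the C8 methine proton (flanked by pyranone carbon C8a and the C7 ketone), the second a C6 proton next to the benzyloxy group, and the C6 terminus of this dianion should add to the ester carbonyl C5 on the neighbouring ring carbon C4a, methoxide leaving and the cyclohexadienedione 12 being deprotonated by the third equivalent so that acidification delivers the benzenoid 5,7-diol 13. The closest known reaction type is the base-mediated Claisen (Dieckmann) cyclisation of methyl 2-(2-oxoalkyl)benzoates to naphthalene-1,3-diols and the biomimetic folding of polycarbonyl chains to phloroglucinol-type rings; new here are the 4-pyranone as template ring and the two α-alkoxy groups on the chain. Ring A closes in a 6-(enolendo)-exo-trig mode through C5–C6, the only skeletal bond formed. No stereocentre is created, and the racemic C8 centre of 11 becomes an sp2 ring carbon. The step needs attack by C6 and not C8, and acylation on carbon and not on oxygen: C8 could only close a four-membered ring, and an enol lactone from attack of O7 on the ester should be reopened by methoxide, whereas C-acylation is made irreversible by aromatisation. Because O1 already sits on C8a, ring A can form in one orientation only, and the chelated 5-OH and the free 7-OH come out differentiated for the next step.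

Step 7
Reactants: 13 6-(benzyloxy)-2-[2-(benzyloxy)-6-methoxyphenyl]-5,7-dihydroxy-8-methoxy-4H-chromen-4-one
Product: 14 6-(benzyloxy)-2-[2-(benzyloxy)-6-methoxyphenyl]-5-hydroxy-7,8-dimethoxy-4H-chromen-4-one
Conditions: MeI (1.1 equiv), K2CO3, acetone, rt
Reagents that add atoms: iodomethane, CI
Why: Williamson methylation of the more acidic 7-OH (para to the C4 carbonyl), while the 5-OH is held in a hydrogen bond to that carbonyl and should stay free, as is general for 5,7-dihydroxyflavones.

Step 8
Reactants: 14 6-(benzyloxy)-2-[2-(benzyloxy)-6-methoxyphenyl]-5-hydroxy-7,8-dimethoxy-4H-chromen-4-one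
Product: 15 5,6,2′-trihydroxy-7,8,6′-trimethoxyflavone, i.e. 5,6-dihydroxy-2-(2-hydroxy-6-methoxyphenyl)-7,8-dimethoxy-4H-chromen-4-one
Conditions: H2 (1 atm), 10% Pd/C, EtOAc–MeOH, rt; work-up under argon
Reagents that add atoms: none
Why: catalytic hydrogenolysis of both benzyl ethers, under which the flavone enone and the methyl ethers are normally untouched; exclusion of air protects the 5,6-dihydroxy unit from oxidation.

**Compound list**

1 | 2-hydroxy-6-methoxybenzaldehyde | COc1cccc(O)c1C=O | starting material
2 | 2-(benzyloxy)-6-methoxybenzaldehyde | COc1cccc(OCc2ccccc2)c1C=O | intermediate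
3 | 1-(benzyloxy)-2-(2,2-dibromoethenyl)-3-methoxybenzene | COc1cccc(OCc2ccccc2)c1C=C(Br)Br | intermediate
4 | lithium [2-(benzyloxy)-6-methoxyphenyl]acetylide | [Li]C#Cc1c(OC)cccc1OCc1ccccc1 | intermediate (not isolated)
5 | 3-[2-(benzyloxy)-6-methoxyphenyl]prop-2-ynoic acid | COc1cccc(OCc2ccccc2)c1C#CC(=O)O | intermediate
6 | methyl 4-methoxy-3-oxobutanoate | COCC(=O)CC(=O)OC | starting material
7 | 3-[2-(benzyloxy)-6-methoxyphenyl]prop-2-ynoyl chloride | COc1cccc(OCc2ccccc2)c1C#CC(=O)Cl | intermediate (not isolated)
8 | methyl 5-[2-(benzyloxy)-6-methoxyphenyl]-2-(methoxyacetyl)-3-oxopent-4-ynoate (enolised) | COCC(=O)C(C(=O)OC)C(=O)C#Cc1c(OC)cccc1OCc1ccccc1 | intermediate (not isolated)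
9 | methyl 6-[2-(benzyloxy)-6-methoxyphenyl]-2-(methoxymethyl)-4-oxo-4H-pyran-3-carboxylate | COCc1oc(-c2c(OC)cccc2OCc2ccccc2)cc(=O)c1C(=O)OC | intermediate
10 | (benzyloxy)acetyl chloride | O=C(Cl)COCc1ccccc1 | starting material
11 | methyl 6-[2-(benzyloxy)-6-methoxyphenyl]-2-[3-(benzyloxy)-1-methoxy-2-oxopropyl]-4-oxo-4H-pyran-3-carboxylate (racemic) | COC(=O)c1c(C(OC)C(=O)COCc2ccccc2)oc(-c2c(OC)cccc2OCc2ccccc2)cc1=O | intermediate
12 | 6-(benzyloxy)-2-[2-(benzyloxy)-6-methoxyphenyl]-7-hydroxy-8-methoxy-4H-chromene-4,5(6H)-dione (racemic, present as its lithium enolate) | COc1cccc(OCc2ccccc2)c1C1=CC(=O)C2=C(O1)C(OC)=C(O)C(OCc1ccccc1)C2=O | intermediate (not isolated)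
13 | 6-(benzyloxy)-2-[2-(benzyloxy)-6-methoxyphenyl]-5,7-dihydroxy-8-methoxy-4H-chromen-4-one | COc1cccc(OCc2ccccc2)c1-c1cc(=O)c2c(O)c(OCc3ccccc3)c(O)c(OC)c2o1 | intermediate
14 | 6-(benzyloxy)-2-[2-(benzyloxy)-6-methoxyphenyl]-5-hydroxy-7,8-dimethoxy-4H-chromen-4-one | COc1cccc(OCc2ccccc2)c1-c1cc(=O)c2c(O)c(OCc3ccccc3)c(OC)c(OC)c2o1 | intermediate
15 | 5,6-dihydroxy-2-(2-hydroxy-6-methoxyphenyl)-7,8-dimethoxy-4H-chromen-4-one | COc1cccc(O)c1-c1cc(=O)c2c(O)c(O)c(OC)c(OC)c2o1 | target

**Step count**

Total: 8 steps. Longest linear sequence: 8 steps (1 to 15); compounds 6 and 10 are purchased and enter at steps 4 and 5.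

**Steps most likely to fail**

Step 6 (ring A closure). The C6 enolate may not form from the stabilised monoanion. Acylation may occur on oxygen and give an enol lactone that does not revert. The pyranone may be opened by the liberated methoxide. The fallback uses known chemistry and brings ring A in ready-made. It sets out from aldehyde 2, which would be condensed (KOH, EtOH, rt, Claisen–Schmidt) with the known 1-(2-hydroxy-3,4,5,6-tetramethoxyphenyl)ethan-1-one F1 to the chalcone (2E)-3-[2-(benzyloxy)-6-methoxyphenyl]-1-(2-hydroxy-3,4,5,6-tetramethoxyphenyl)prop-2-en-1-one F2. Oxidative cyclisation (cat. I2, DMSO, 120 °C) would give 2-[2-(benzyloxy)-6-methoxyphenyl]-5,6,7,8-tetramethoxy-4H-chromen-4-one F3. Hydrogenolysis (H2, 10% Pd/C) would free the phenol 2-(2-hydroxy-6-methoxyphenyl)-5,6,7,8-tetramethoxy-4H-chromen-4-one F4. Chelation-controlled cleavage of the 5- and 6-methyl ethers with anhydrous AlBr3 in MeCN, a known selective demethylation of 5,6,7,8-tetramethoxyflavones, would rejoin the route at target 15.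

Step 5 (lateral acylation). The acid chloride may be consumed by the silylamide base. The extended enolate may be acylated on oxygen or twice. The product enolate may cyclise before the quench. The fallback replaces acylation by aldol addition and oxidation. It sets out from 9, whose lithium enolate (LiN(SiMe3)2, 1.1 equiv, THF, −78 °C) would add to (benzyloxy)acetaldehyde, with a cold AcOH quench, to give methyl 6-[2-(benzyloxy)-6-methoxyphenyl]-2-[3-(benzyloxy)-2-hydroxy-1-methoxypropyl]-4-oxo-4H-pyran-3-carboxylate F5 as a mixture of diastereomers. Dess–Martin periodinane (NaHCO3, CH2Cl2) would oxidise it to the ketone, rejoining the route at 11.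

Step 4 (pyranone assembly). HCl or amine may add across the triple bond of the electron-rich ynoyl chloride. The keto ester may be acylated on oxygen. The ring may close 5-exo in place of 6-endo. The fallback avoids the alkyne and closes the ring by cyclodehydration. It sets out from aldehyde 2, which would be oxidised (NaClO2, NaH2PO4, 2-methylbut-2-ene, t-BuOH–H2O) to 2-(benzyloxy)-6-methoxybenzoic acid F6. Coupling with Meldrum's acid (DCC, DMAP, CH2Cl2) would give 5-{[2-(benzyloxy)-6-methoxyphenyl](hydroxy)methylidene}-2,2-dimethyl-1,3-dioxane-4,6-dione F7. Heating F7 with keto ester 6 in toluene would release the aroylketene 3-[2-(benzyloxy)-6-methoxyphenyl]-3-oxoprop-1-en-1-one F8, which is captured at the central carbon of 6 to give methyl 5-[2-(benzyloxy)-6-methoxyphenyl]-2-(methoxyacetyl)-3,5-dioxopentanoate F9. Acid-mediated cyclodehydration (TFA, CH2Cl2) would rejoin the route at 9.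

**Further compounds**

F1 | step 6 | 1-(2-hydroxy-3,4,5,6-tetramethoxyphenyl)ethan-1-one | CC(=O)c1c(O)c(OC)c(OC)c(OC)c1OC
F2 | step 6 | (2E)-3-[2-(benzyloxy)-6-methoxyphenyl]-1-(2-hydroxy-3,4,5,6-tetramethoxyphenyl)prop-2-en-1-one | COc1cccc(OCc2ccccc2)c1/C=C/C(=O)c1c(O)c(OC)c(OC)c(OC)c1OC
F3 | step 6 | 2-[2-(benzyloxy)-6-methoxyphenyl]-5,6,7,8-tetramethoxy-4H-chromen-4-one | COc1cccc(OCc2ccccc2)c1-c1cc(=O)c2c(OC)c(OC)c(OC)c(OC)c2o1
F4 | step 6 | 2-(2-hydroxy-6-methoxyphenyl)-5,6,7,8-tetramethoxy-4H-chromen-4-one | COc1cccc(O)c1-c1cc(=O)c2c(OC)c(OC)c(OC)c(OC)c2o1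
F5 | step 5 | methyl 6-[2-(benzyloxy)-6-methoxyphenyl]-2-[3-(benzyloxy)-2-hydroxy-1-methoxypropyl]-4-oxo-4H-pyran-3-carboxylate (mixture of diastereomers) | COC(=O)c1c(C(OC)C(O)COCc2ccccc2)oc(-c2c(OC)cccc2OCc2ccccc2)cc1=O
F6 | step 4 | 2-(benzyloxy)-6-methoxybenzoic acid | COc1cccc(OCc2ccccc2)c1C(=O)O
F7 | step 4 | 5-{[2-(benzyloxy)-6-methoxyphenyl](hydroxy)methylidene}-2,2-dimethyl-1,3-dioxane-4,6-dione | COc1cccc(OCc2ccccc2)c1C(O)=C1C(=O)OC(C)(C)OC1=O
F8 | step 4 | 3-[2-(benzyloxy)-6-methoxyphenyl]-3-oxoprop-1-en-1-one (transient aroylketene) | COc1cccc(OCc2ccccc2)c1C(=O)C=C=O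
F9 | step 4 | methyl 5-[2-(benzyloxy)-6-methoxyphenyl]-2-(methoxyacetyl)-3,5-dioxopentanoate | COCC(=O)C(C(=O)OC)C(=O)CC(=O)c1c(OC)cccc1OCc1ccccc1
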